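The equivalent of Sub was my unit. Sub stood at 0.8 % at the first reading of the south-west run and 0.5 % at 8.00 min in the north-east run, so I treated each flask as the sharing out of one equivalent of Sub, with time out of the question.

the same everywhere: Sub 0.50 M

| run | Rea | Rea2 | Oth | temperature | remark | time |
|---|---|---|---|---|---|---|
| south-west | 1 equiv | 1.3 equiv | 0.10 M | 30 °C | run made earlier |  |
| north-east | 4 equiv | 1.3 equiv | 0.10 M | 42 °C | run made earlier |  |
| north | 2 equiv | 2.6 equiv | 0.10 M | 30 °C | run made earlier |  |
| grey | 2.00 equiv | 1.30 equiv | 0.100 M | 50 °C |  | 80 min |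
| ochre | 2.00 equiv | 1.30 equiv | 0.100 M | 35 °C |  | 80 min |

| run | time / min | Pdt / % | Sub / % |
|---|---|---|---|
| south-west | 40.0 | 34.9 | 0.8 |
| south-west | 80.0 | 35.1 | 0.8 |
| south-west | 150 | 34.5 | 0.5 |
| north-east | 8.00 | 65.8 | 0.5 |
| north-east | 25.0 | 65.3 | 0 |
| north-east | 40.0 | 66.6 | 0.6 |
| north-east | 60.0 | 66.7 | 0.4 |
| north | 40.0 | 33.5 | 0 |
| north | 80.0 | 33.3 | 0 |
| north | 150 | 32.2 | 0 |

(each reading ± 0.5 percentage points)

* which flask leads in amount of Pdt, in percent of the Sub charged ("all alike" within 1.5 percentage points) (grey / ochre / all alike)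
* how much Pdt is there at the end, in percent of the Sub charged: grey
* how much Pdt is there at the end, in percent of the Sub charged: ochre



I booked Pdt against Rea and the remainder of Sub against Rea2, a guess, since that remainder was never measured. If both reactions are first order in Sub and in their reagent, the instantaneous rates stand as s·c(Rea) to c(Rea2). Here s is the ratio of ln(fraction of Rea left) to ln(fraction of Rea2 left), counting only what Sub takes. The runs gave 0.625 (south-west), 0.613 (north-east) and 0.614 (north). I carried their mean, the selectivity factor s = 0.618.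

At the start of grey or ochre, the share of Sub going to Pdt is s·c(Rea)/(s·c(Rea) + c(Rea2)), which gave 48.7 %. The objection was that this holds for one moment. In grey and ochre Rea2 is the smaller charge, so the comparison drifts. With Sub nearly gone, the same ratio on what remained gave 54.3 %, more than at the start. The mean of the two, 51.5 %, was my figure for both flasks.

A second doubt was temperature. The north-east run at 42 °C gave much the same s as those at 30 °C, which covers ochre, but grey at 50 °C lies beyond the runs. A third was Oth, which might take Rea2 unseen by my count, and this I could not compute away.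

The forecast said all alike, with grey at 50 % (46 % to 53 %) and ochre at 50 % (48 % to 52 %), judging that “temperature has little effect on selectivity”. Its central values stood below my 51.5 %.

The simulation gave grey 49.8 % and ochre 50.5 %, so all alike, a gap of 0.7 percentage points.

    Rea → Sdp (k = 2.70 × 10⁻⁴ s⁻¹, Ea = 100 kJ mol⁻¹)
    Rea2 + Oth → Sdp3 (k = 0.0130 M⁻¹ s⁻¹, Ea = 69.0 kJ mol⁻¹)
    Sub + Rea2 → Sdp2 (k = 0.0300 M⁻¹ s⁻¹, Ea = 57.0 kJ mol⁻¹)
    Sub + Rea → Pdt (k = 0.0170 M⁻¹ s⁻¹, Ea = 55.0 kJ mol⁻¹)
    (constants at 50 °C)

The neighbour flask is ochre with 3.40 equiv of Rea. There my share at the start was 61.8 %, and with Sub nearly gone it was 65.2 %, with a mean of 63.5 %. That neighbour flask held 62.6 % of Pdt.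

(The data are simulated for substances that don't exist; noise was put on by code.)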